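The cyclohexanone ring is cut at C1–C2 (ketone carbon to its CH2) and the cyclobutane at C5–C11 (the CH next to CMe2 to the bridgehead alpha-carbon of the ketone). The key step closes both in one flask: a Dieckmann-type acylation of a tert-butyl ester enolate (C2) on a gamma-lactone carbonyl (C1, tethered to the C9 oxygen) gives a beta-keto ester, whose dianion is alkylated at C11 by the C5 tosylate (4-exo-tet). It exploits that C1 is an acyl carbon flanked by C11, which sits 1,3 to C5 across the C4–C10 bond of the cycloheptane. The precursor is a fully substituted monocyclic cycloheptane built by Ireland–Claisen and aldol chemistry.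

Key step: step 17

Remark on numbering: atoms carry longipinane locants throughout. C1 is the ketone carbon, C2 its CH2, C3 the CH(CH3), C4 and C11 the cyclobutane CH atoms bonded to C3 and C1, C5 the cyclobutane CH bonded to C6 (CMe2), C7 the acetoxy carbon, C8 the ring CH2, C9 the angeloyloxy carbon, C10 the quaternary methyl carbon. "Cis" and "trans" refer to the cycloheptane ring C4–C5–C6–C7–C8–C9–C10.

Assumption: compounds 1, 5, 14 and 29 are taken as commercial. The ester-bearing carbon C2 in 27, 28, 31 and 32 is an epimeric or enolic mixture and is drawn without configuration; it is removed in step 19.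

Step 1
Reactants: 1 tert-butyl(but-3-yn-1-yloxy)dimethylsilane
Product: 3 (E)-6-(tert-butyldimethylsilyloxy)-4-methylhex-3-en-2-one, via alkenylalane 2 (not isolated)
Conditions: Me3Al, Cp2ZrCl2 (0.25 equiv), CH2Cl2, 0 °C to rt; then ZnCl2, Pd(PPh3)4 (5 mol %), AcCl, THF, 0 °C to rt
Reagents that add atoms: trimethylaluminium C[Al](C)C; acetyl chloride CC(=O)Cl
Why: Zirconium-catalysed syn-carboalumination (Negishi) places methyl and aluminium cis on the terminal alkyne, and transmetalation to zinc followed by palladium-catalysed acylation with retention (Negishi acylation) should give the E-enone that carries C9, C10, C11 and C1.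

Step 2
Reactants: 3 (E)-6-(tert-butyldimethylsilyloxy)-4-methylhex-3-en-2-one
Product: 4 (2S,3E)-6-(tert-butyldimethylsilyloxy)-4-methylhex-3-en-2-ol
Conditions: (R)-2-methyl-CBS-oxazaborolidine (0.1 equiv), BH3·SMe2, THF, −30 °C
Reagents that add atoms: none
Why: Corey–Bakshi–Shibata reduction, in which the alkenyl group acts as the large and the methyl as the small substituent, so the (R)-catalyst should give the (S)-allylic alcohol that later controls C4 and C10.

Step 3
Reactants: 5 (R)-5-methoxy-3-methyl-5-oxopentanoic acid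
Product: 6 1-tert-butyl 5-methyl (S)-3-methylpentanedioate
Conditions: isobutylene, H2SO4 (cat.), CH2Cl2, rt, sealed vessel
Reagents that add atoms: isobutylene CC(C)=C
Why: Acid-catalysed addition of the carboxylic acid to isobutylene (tert-butyl ester formation) leaves the C3 stereocenter untouched; the descriptor changes only because the priorities change.

Step 4
Reactants: 6 1-tert-butyl 5-methyl (S)-3-methylpentanedioate
Product: 7 (S)-5-tert-butoxy-3-methyl-5-oxopentanoic acid
Conditions: LiOH·H2O, THF/H2O, 0 °C; then 1 M HCl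
Reagents that add atoms: lithium hydroxide [Li+].[OH-]
Why: Chemoselective saponification, in which hydroxide attacks the methyl ester while the tert-butyl ester is inert, frees the carboxyl group that becomes C5 and leaves the tert-butyl ester on the C2 side.

Step 5
Reactants: 7 (S)-5-tert-butoxy-3-methyl-5-oxopentanoic acid; 4 (2S,3E)-6-(tert-butyldimethylsilyloxy)-4-methylhex-3-en-2-ol
Product: 8 1-tert-butyl 5-[(2S,3E)-6-(tert-butyldimethylsilyloxy)-4-methylhex-3-en-2-yl] (S)-3-methylpentanedioate
Conditions: DCC, DMAP (cat.), CH2Cl2, 0 °C to rt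
Reagents that add atoms: none
Why: Steglich esterification acylates the secondary allylic alcohol at oxygen, so the carbinol configuration is retained.

Step 6
Reactants: 8 1-tert-butyl 5-[(2S,3E)-6-(tert-butyldimethylsilyloxy)-4-methylhex-3-en-2-yl] (S)-3-methylpentanedioate
Product: 11 (2R,3R,4E)-2-[(2R)-4-tert-butoxy-4-oxobutan-2-yl]-3-[2-(tert-butyldimethylsilyloxy)ethyl]-3-methylhex-4-enoic acid, via bis(trimethylsilyl) ketene acetal 9 (not isolated), via rearranged trimethylsilyl ester 10 (not isolated)
Conditions: LiN(i-Pr)2 (2.6 equiv), Me3SiCl (4 equiv, present from the start), THF, −78 °C to 60 °C; then 1 M HCl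
Reagents that add atoms: none
Why: Ireland–Claisen rearrangement, in which kinetic enolisation in THF puts the C3 chain cis to the allylic oxygen and a chair transition state with the carbinol methyl equatorial transfers the (S)-carbinol chirality to C4 and to the quaternary C10 (new C4–C10 bond, E-propenyl group), while the tert-butyl ester is silylated only as a spectator and returns on acidic work-up.

Step 7
Reactants: 11 (2R,3R,4E)-2-[(2R)-4-tert-butoxy-4-oxobutan-2-yl]-3-[2-(tert-butyldimethylsilyloxy)ethyl]-3-methylhex-4-enoic acid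
Product: 13 tert-butyl (3R,4R,5R,6E)-5-[2-(tert-butyldimethylsilyloxy)ethyl]-4-formyl-3,5-dimethyloct-6-enoate, via acid chloride 12 (not isolated)
Conditions: 1-chloro-N,N,2-trimethylprop-1-en-1-amine, CH2Cl2, 0 °C; then LiAlH(Ot-Bu)3, THF, −78 °C
Reagents that add atoms: none
Why: Neutral acid chloride formation followed by partial hydride reduction with LiAlH(Ot-Bu)3 should stop at the C5 aldehyde without touching the tert-butyl ester, the silyl ether or the configuration at C4.

Step 8
Reactants: 13 tert-butyl (3R,4R,5R,6E)-5-[2-(tert-butyldimethylsilyloxy)ethyl]-4-formyl-3,5-dimethyloct-6-enoate; 14 3-bromo-3-methylbutan-2-one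
Product: 16 tert-butyl (3R,4R,5R,6E)-5-[2-(tert-butyldimethylsilyloxy)ethyl]-4-[(1S)-1-hydroxy-2,2-dimethyl-3-oxobutyl]-3,5-dimethyloct-6-enoate, via samarium enolate 15 (not isolated)
Conditions: SmI2 (2.2 equiv), THF, −78 °C, 13 and 14 added together
Reagents that add atoms: none
Why: Samarium Reformatsky-type aldol, in which SmI2 reduces the bromo ketone regiospecifically to the tetrasubstituted trivalent samarium enolate, which should add to the aldehyde anti to the quaternary C10 group (Felkin–Anh) and so set C5 while forming the C5–C6 bond.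

Step 9
Reactants: 16 tert-butyl (3R,4R,5R,6E)-5-[2-(tert-butyldimethylsilyloxy)ethyl]-4-[(1S)-1-hydroxy-2,2-dimethyl-3-oxobutyl]-3,5-dimethyloct-6-enoate
Product: 17 C5 tosylate of 16
Conditions: TsCl, 1-methylimidazole, Et3N, CH2Cl2, 0 °C to rt
Reagents that add atoms: p-toluenesulfonyl chloride Cc1ccc(cc1)S(Cl)(=O)=O
Why: O-sulfonylation through the N-sulfonylimidazolium salt retains C5, and a tosylate is chosen because, unlike a mesylate, it has no acidic alpha-hydrogen for the strong-base step 17.

Step 10
Reactants: 17 C5 tosylate of 16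
Product: 18 keto aldehyde with C9 as a formyl group on C10 and C7 as a methyl ketone
Conditions: O3, CH2Cl2, −78 °C; then PPh3
Reagents that add atoms: ozone [O-][O+]=O
Why: Ozonolysis with reductive work-up cleaves the only C=C bond and unmasks the non-enolisable C9 aldehyde on the quaternary carbon.

Step 11
Reactants: 18 keto aldehyde with C9 as a formyl group on C10 and C7 as a methyl ketone
Product: 19 cycloheptenone (C7 ketone, C8=C9 double bond) with the C4 side chain cis to the C10 silyloxyethyl arm and trans to the C5 tosylate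
Conditions: Bn2NH·CF3CO2H (0.5 equiv), toluene, 60 °C
Reagents that add atoms: none
Why: Amine-salt-catalysed intramolecular aldol condensation (7-exo-trig aldol, then dehydration) can give only one enone because the methyl ketone enolises only toward C8 and the aldehyde cannot enolise.

Step 12
Reactants: 19 cycloheptenone (C7 ketone, C8=C9 double bond)
Product: 21 beta-hydroxy ketone with C9–OH cis to the C10 methyl, via pinacol boronate 20 (not isolated)
Conditions: CuCl (5 mol %), Xantphos (5 mol %), NaOt-Bu (10 mol %), B2pin2, MeOH, THF, rt; then NaBO3·4H2O, THF/H2O, rt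
Reagents that add atoms: sodium perborate [Na+].[O-]OB=O
Why: Copper-catalysed conjugate borylation followed by perborate oxidation with retention, in which the monovalent copper boryl should attack C9 on the face of the C10 methyl, away from the C10 silyloxyethyl arm and the C4 side chain.

Step 13
Reactants: 21 beta-hydroxy ketone with C9–OH cis to the C10 methyl
Product: 22 trans-C7,C9-diol
Conditions: Me4NBH(OAc)3, AcOH/MeCN, −30 °C
Reagents that add atoms: none
Why: Evans–Saksena hydroxyl-directed reduction delivers hydride intramolecularly from the C9-bound acetoxyborohydride to the same face of the C7 ketone and should give the 1,3-anti diol, setting C7.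

Step 14
Reactants: 22 trans-C7,C9-diol
Product: 23 triol with free primary C1–OH
Conditions: HF·pyridine, THF/pyridine, 0 °C to rt
Reagents that add atoms: none
Why: Fluoride-mediated cleavage of the primary tert-butyldimethylsilyl ether leaves the tosylate and the tert-butyl ester intact.

Step 15
Reactants: 23 triol with free primary C1–OH
Product: 25 trans-fused gamma-lactone (C9–O–C1(=O)–C11–C10) with free C7–OH, via lactol 24 (not isolated)
Conditions: TEMPO (0.2 equiv), PhI(OAc)2 (2.5 equiv), CH2Cl2, rt
Reagents that add atoms: none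
Why: TEMPO/PhI(OAc)2 oxidation is selective for the primary alcohol, and the aldehyde is trapped by C9–OH as a five-membered lactol that is oxidised on to the lactone, which brings C1 to the acyl level and distinguishes the C9 from the C7 hydroxyl.

Step 16
Reactants: 25 trans-fused gamma-lactone with free C7–OH
Product: 26 C7 triethylsilyl ether of 25
Conditions: Et3SiOTf, 2,6-lutidine, CH2Cl2, −78 to 0 °C
Reagents that add atoms: triethylsilyl trifluoromethanesulfonate CC[Si](CC)(CC)OS(=O)(=O)C(F)(F)F
Why: Silyl triflate silylation caps the hindered C7–OH so that no C7 alkoxide can displace the trans C5 tosylate (oxetane formation) in step 17.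

Step 17
Reactants: 26 C7 triethylsilyl ether of 25
Product: 28 tricyclic beta-keto ester (longipinan-1-one core with C2–CO2t-Bu, C7–OSiEt3, C9–OH), via bicyclic keto ester 27 (not isolated)
Conditions: LiN(SiMe3)2 (2.2 equiv), THF, −78 to 0 °C; then LiN(i-Pr)2 (2.5 equiv), THF/DMPU, −78 to 40 °C; aq. NH4Cl
Reagents that add atoms: none
Why: LiN(SiMe3)2 forms the tert-butyl ester enolate at C2, which attacks the lactone carbonyl C1 (Dieckmann-type acylation, 6-exo-trig, the lactone releasing the C9 alkoxide as a built-in leaving group), and LiN(i-Pr)2 then deprotonates the resulting beta-keto ester enolate at C11 to the dianion, whose gamma-carbon displaces the C5 tosylate with inversion (4-exo-tet). The closest known reaction types are the Dieckmann condensation, the gamma-alkylation of beta-keto ester dianions and the ketone-enolate displacement of a neopentyl-type secondary sulfonate that is an established way to close bridged cyclobutanes. The C1–C2 bond closes the cyclohexanone ring cis-fused on the cycloheptane because the C4 and C10 arms are cis, and the C5–C11 bond closes the four-membered ring across the C4–C10 bond. C11 is fixed by the geometry of the bridged cyclobutane, C5 by inversion of the Felkin-derived tosylate, and C2 is left undefined and removed later. The step needs C- over O-alkylation and substitution over elimination: the dianion reacts at its gamma-carbon, lithium counter-ions disfavour O-alkylation, C6 has no hydrogen and the only beta-hydrogen (C4–H) is cis to the tosylate so anti-elimination is blocked, the tert-butyl ester cannot serve as acyl acceptor, and the C9 alkoxide is on the same face as the tosylate and cannot displace it.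

Step 18
Reactants: 28 tricyclic beta-keto ester; 29 angelic acid ((Z)-2-methylbut-2-enoic acid)
Product: 31 C9 angelate of 28, via mixed anhydride 30 (not isolated)
Conditions: 29, 2,4,6-trichlorobenzoyl chloride, Et3N, toluene, rt; then 28, toluene, 80 °C
Reagents that add atoms: none
Why: Yamaguchi-type mixed anhydride esterification run without DMAP is a known way to acylate hindered secondary alcohols with angelic acid without Z-to-E isomerisation to the tiglate.

Step 19
Reactants: 31 C9 angelate of 28
Product: 33 7-hydroxy-9-angeloyloxylongipinan-1-one, via keto acid 32 (not isolated)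
Conditions: CF3CO2H/CH2Cl2 (1:4), 0 °C to rt; then toluene, 70 °C
Reagents that add atoms: none
Why: Acidolysis removes the tert-butyl ester (loss of isobutylene) and the triethylsilyl ether, and the beta-keto acid should decarboxylate on warming to leave the C2 methylene without touching C3 or the angelate.

Step 20
Reactants: 33 7-hydroxy-9-angeloyloxylongipinan-1-one
Product: 34 CNP0204102.1 ((3R,4S,5S,7S,9S,10R,11R)-7-acetoxy-9-angeloyloxylongipinan-1-one)
Conditions: Ac2O, pyridine, DMAP (cat.), CH2Cl2, rt
Reagents that add atoms: acetic anhydride CC(=O)OC(C)=O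
Why: DMAP-catalysed O-acetylation of the C7 alcohol proceeds with retention and at room temperature should not isomerise the angelate.

Compound list
1 | tert-butyl(but-3-yn-1-yloxy)dimethylsilane | C#CCCO[Si](C)(C)C(C)(C)C | starting material
2 | (E)-[4-(tert-butyldimethylsilyloxy)-2-methylbut-1-en-1-yl]dimethylaluminium | C[Al](C)/C=C(\C)CCO[Si](C)(C)C(C)(C)C | intermediate
3 | (E)-6-(tert-butyldimethylsilyloxy)-4-methylhex-3-en-2-one | CC(=O)/C=C(\C)CCO[Si](C)(C)C(C)(C)C | intermediate
4 | (2S,3E)-6-(tert-butyldimethylsilyloxy)-4-methylhex-3-en-2-ol | C[C@H](O)/C=C(\C)CCO[Si](C)(C)C(C)(C)C | intermediate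
5 | (R)-5-methoxy-3-methyl-5-oxopentanoic acid (methyl hydrogen (R)-3-methylglutarate) | COC(=O)C[C@H](C)CC(=O)O | starting material
6 | 1-tert-butyl 5-methyl (S)-3-methylpentanedioate | COC(=O)C[C@H](C)CC(=O)OC(C)(C)C | intermediate
7 | (S)-5-tert-butoxy-3-methyl-5-oxopentanoic acid | OC(=O)C[C@H](C)CC(=O)OC(C)(C)C | intermediate
8 | 1-tert-butyl 5-[(2S,3E)-6-(tert-butyldimethylsilyloxy)-4-methylhex-3-en-2-yl] (S)-3-methylpentanedioate | CC(C)(C)OC(=O)C[C@@H](C)CC(=O)O[C@@H](C)/C=C(\C)CCO[Si](C)(C)C(C)(C)C | intermediate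
9 | bis(trimethylsilyl) ketene acetal of 8 (C3 chain cis to the allylic oxygen) | CC(C)(C)O/C(O[Si](C)(C)C)=C\[C@@H](C)/C=C(/O[Si](C)(C)C)O[C@@H](C)/C=C(\C)CCO[Si](C)(C)C(C)(C)C | intermediate
10 | trimethylsilyl ester of 11 with the tert-butyl ester still as its silyl ketene acetal | CC(C)(C)O/C(O[Si](C)(C)C)=C\[C@@H](C)[C@@H](C(=O)O[Si](C)(C)C)[C@](C)(CCO[Si](C)(C)C(C)(C)C)/C=C/C | intermediate
11 | (2R,3R,4E)-2-[(2R)-4-tert-butoxy-4-oxobutan-2-yl]-3-[2-(tert-butyldimethylsilyloxy)ethyl]-3-methylhex-4-enoic acid | OC(=O)[C@H]([C@H](C)CC(=O)OC(C)(C)C)[C@](C)(CCO[Si](C)(C)C(C)(C)C)/C=C/C | intermediate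
12 | acid chloride of 11 | ClC(=O)[C@H]([C@H](C)CC(=O)OC(C)(C)C)[C@](C)(CCO[Si](C)(C)C(C)(C)C)/C=C/C | intermediate
13 | tert-butyl (3R,4R,5R,6E)-5-[2-(tert-butyldimethylsilyloxy)ethyl]-4-formyl-3,5-dimethyloct-6-enoate | O=C[C@H]([C@H](C)CC(=O)OC(C)(C)C)[C@](C)(CCO[Si](C)(C)C(C)(C)C)/C=C/C | intermediate
14 | 3-bromo-3-methylbutan-2-one | CC(=O)C(C)(C)Br | starting material
15 | diiodosamarium enolate of 3-methylbutan-2-one (tetrasubstituted) | CC(O[Sm](I)I)=C(C)C | intermediate
16 | tert-butyl (3R,4R,5R,6E)-5-[2-(tert-butyldimethylsilyloxy)ethyl]-4-[(1S)-1-hydroxy-2,2-dimethyl-3-oxobutyl]-3,5-dimethyloct-6-enoate | CC(=O)C(C)(C)[C@@H](O)[C@H]([C@H](C)CC(=O)OC(C)(C)C)[C@](C)(CCO[Si](C)(C)C(C)(C)C)/C=C/C | intermediate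
17 | C5 tosylate of 16 | CC(=O)C(C)(C)[C@@H](OS(=O)(=O)c1ccc(C)cc1)[C@H]([C@H](C)CC(=O)OC(C)(C)C)[C@](C)(CCO[Si](C)(C)C(C)(C)C)/C=C/C | intermediate
18 | keto aldehyde (C9 formyl on C10, C7 methyl ketone, C5 tosylate) | CC(=O)C(C)(C)[C@@H](OS(=O)(=O)c1ccc(C)cc1)[C@H]([C@H](C)CC(=O)OC(C)(C)C)[C@](C)(CCO[Si](C)(C)C(C)(C)C)C=O | intermediate
19 | cycloheptenone (C7 ketone, C8=C9): C10 methyl and 2-silyloxyethyl, C4 side chain cis to that arm, C5 tosyloxy trans to the side chain, C6 gem-dimethyl | O=C1C=C[C@@](C)(CCO[Si](C)(C)C(C)(C)C)[C@@H]([C@H](C)CC(=O)OC(C)(C)C)[C@H](OS(=O)(=O)c2ccc(C)cc2)C1(C)C | intermediate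
20 | C9 pinacol boronate of the saturated ketone (boron cis to the C10 methyl) | O=C1C[C@H](B2OC(C)(C)C(C)(C)O2)[C@@](C)(CCO[Si](C)(C)C(C)(C)C)[C@@H]([C@H](C)CC(=O)OC(C)(C)C)[C@H](OS(=O)(=O)c3ccc(C)cc3)C1(C)C | intermediate
21 | beta-hydroxy ketone (C9–OH cis to the C10 methyl, C7 ketone) | O=C1C[C@H](O)[C@@](C)(CCO[Si](C)(C)C(C)(C)C)[C@@H]([C@H](C)CC(=O)OC(C)(C)C)[C@H](OS(=O)(=O)c2ccc(C)cc2)C1(C)C | intermediate
22 | trans-C7,C9-diol (C7–OH cis to the C4 side chain) | O[C@H]1C[C@H](O)[C@@](C)(CCO[Si](C)(C)C(C)(C)C)[C@@H]([C@H](C)CC(=O)OC(C)(C)C)[C@H](OS(=O)(=O)c2ccc(C)cc2)C1(C)C | intermediate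
23 | triol (C1, C7 and C9 hydroxyls free) | O[C@H]1C[C@H](O)[C@@](C)(CCO)[C@@H]([C@H](C)CC(=O)OC(C)(C)C)[C@H](OS(=O)(=O)c2ccc(C)cc2)C1(C)C | intermediate
24 | lactol between C1 and the C9 oxygen | O[C@H]1C[C@@H]2OC(O)C[C@@]2(C)[C@@H]([C@H](C)CC(=O)OC(C)(C)C)[C@H](OS(=O)(=O)c3ccc(C)cc3)C1(C)C | intermediate
25 | trans-fused gamma-lactone (C9–O–C1(=O)–C11–C10), C7–OH free | O[C@H]1C[C@@H]2OC(=O)C[C@@]2(C)[C@@H]([C@H](C)CC(=O)OC(C)(C)C)[C@H](OS(=O)(=O)c3ccc(C)cc3)C1(C)C | intermediate
26 | C7 triethylsilyl ether of 25 | CC[Si](CC)(CC)O[C@H]1C[C@@H]2OC(=O)C[C@@]2(C)[C@@H]([C@H](C)CC(=O)OC(C)(C)C)[C@H](OS(=O)(=O)c3ccc(C)cc3)C1(C)C | intermediate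
27 | bicyclic beta-keto ester (cyclohexanone cis-fused on the cycloheptane, C9–OH, C5 tosylate, C7–OSiEt3) | CC[Si](CC)(CC)O[C@H]1C[C@H](O)[C@@]2(C)CC(=O)C(C(=O)OC(C)(C)C)[C@@H](C)[C@H]2[C@H](OS(=O)(=O)c3ccc(C)cc3)C1(C)C | intermediate
28 | tricyclic beta-keto ester: tert-butyl 9-hydroxy-1-oxo-7-(triethylsilyloxy)longipinane-2-carboxylate | O[C@H]1C[C@H](O[Si](CC)(CC)CC)C(C)(C)[C@H]2[C@@H]3[C@H](C)C(C(=O)OC(C)(C)C)C(=O)[C@H]2[C@@]31C | intermediate
29 | angelic acid ((Z)-2-methylbut-2-enoic acid) | C/C=C(/C)C(=O)O | starting material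
30 | (Z)-2-methylbut-2-enoic 2,4,6-trichlorobenzoic anhydride | C/C=C(/C)C(=O)OC(=O)c1c(Cl)cc(Cl)cc1Cl | intermediate
31 | C9 angelate of 28 | C/C=C(/C)C(=O)O[C@H]1C[C@H](O[Si](CC)(CC)CC)C(C)(C)[C@H]2[C@@H]3[C@H](C)C(C(=O)OC(C)(C)C)C(=O)[C@H]2[C@@]31C | intermediate
32 | 9-angeloyloxy-7-hydroxy-1-oxolongipinane-2-carboxylic acid | C/C=C(/C)C(=O)O[C@H]1C[C@H](O)C(C)(C)[C@H]2[C@@H]3[C@H](C)C(C(=O)O)C(=O)[C@H]2[C@@]31C | intermediate
33 | 9-angeloyloxy-7-hydroxylongipinan-1-one | C/C=C(/C)C(=O)O[C@H]1C[C@H](O)C(C)(C)[C@H]2[C@@H]3[C@H](C)CC(=O)[C@H]2[C@@]31C | intermediate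
34 | CNP0204102.1, (3R,4S,5S,7S,9S,10R,11R)-7-acetoxy-9-angeloyloxylongipinan-1-one | C/C=C(/C)C(=O)O[C@H]1C[C@H](OC(C)=O)C(C)(C)[C@H]2[C@@H]3[C@H](C)CC(=O)[C@H]2[C@@]31C | target

Total step count: 20. Longest linear sequence: 18 steps (steps 1, 2 and 5 to 20 from compound 1; equally steps 3 to 20 from compound 5).

Steps most likely to fail

Step 17. The displacement at the neopentyl-type C5 may be too slow, so that O-alkylation of the enolate to a bridged enol ether or decomposition of the tosylate competes. The acylation on the trans-fused lactone may also stall at the hemiketal stage. The fallback sets out from 26 and returns at 28. Ammonolysis (NH3, MeOH) should open the lactone to the C9-hydroxy primary amide F1. Dehydration ((CF3CO)2O, pyridine; then K2CO3, MeOH to free C9–OH) should give the hydroxy nitrile F2. With excess LiN(i-Pr)2 in THF/DMPU the nitrile anion, a small and strong carbon nucleophile with no oxygen terminus, should close the cyclobutane at C5 first. The tert-butyl ester enolate should then add to the nitrile (Thorpe–Ziegler addition) to give the cyclic enamino ester F3. Mild hydrolysis (aq. AcOH, THF) should convert F3 into 28.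

Step 12. Poor facial selectivity at C9 is possible, because the two faces of the enone differ only by the substituents on the neighbouring quaternary C10 and by the ring conformation. The fallback sets out from 19 and returns at 21. A reagent-controlled nucleophilic epoxidation (t-BuOOH, La(Oi-Pr)3, whichever BINOL enantiomer leads to the drawn configuration, Ph3As=O, THF) should give the epoxy ketone F4 with the oxygen on the face of the C10 methyl. Reductive cleavage of the alpha C–O bond (SmI2, THF/MeOH, −78 °C) should then give 21.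

Step 11. The seven-membered aldol condensation may stop at a reversible aldol stage or give way to intermolecular condensation. The fallback sets out from 13 and returns at 19, closing the ring by olefination. The dianion of commercial dimethyl (3-methyl-2-oxobutyl)phosphonate (NaH, then n-BuLi, THF) should add through its tertiary gamma-carbon to aldehyde 13 to give the hydroxy keto phosphonate F5. Tosylation as in step 9 should give F6, and ozonolysis as in step 10 the phosphonate aldehyde F7. An intramolecular Horner–Wadsworth–Emmons reaction (LiCl, DBU, MeCN) should then give 19.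

Further compounds
F1 | step 17 | C9-hydroxy primary amide from ammonolysis of lactone 26 | CC[Si](CC)(CC)O[C@H]1C[C@H](O)[C@@](C)(CC(N)=O)[C@@H]([C@H](C)CC(=O)OC(C)(C)C)[C@H](OS(=O)(=O)c2ccc(C)cc2)C1(C)C
F2 | step 17 | C9-hydroxy nitrile (C1 as cyano group) | CC[Si](CC)(CC)O[C@H]1C[C@H](O)[C@@](C)(CC#N)[C@@H]([C@H](C)CC(=O)OC(C)(C)C)[C@H](OS(=O)(=O)c2ccc(C)cc2)C1(C)C
F3 | step 17 | tricyclic enamino ester (C1 amino, C1=C2 double bond, C2–CO2t-Bu) | O[C@H]1C[C@H](O[Si](CC)(CC)CC)C(C)(C)[C@H]2[C@@H]3[C@H](C)C(C(=O)OC(C)(C)C)=C(N)[C@H]2[C@@]31C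
F4 | step 12 | C8,C9-epoxy ketone (oxygen cis to the C10 methyl) | O=C1[C@@H]2O[C@@H]2[C@@](C)(CCO[Si](C)(C)C(C)(C)C)[C@@H]([C@H](C)CC(=O)OC(C)(C)C)[C@H](OS(=O)(=O)c3ccc(C)cc3)C1(C)C
F5 | step 11 | hydroxy keto phosphonate (C8 bearing the dimethyl phosphonate) | COP(=O)(OC)CC(=O)C(C)(C)[C@@H](O)[C@H]([C@H](C)CC(=O)OC(C)(C)C)[C@](C)(CCO[Si](C)(C)C(C)(C)C)/C=C/C
F6 | step 11 | C5 tosylate of F5 | COP(=O)(OC)CC(=O)C(C)(C)[C@@H](OS(=O)(=O)c1ccc(C)cc1)[C@H]([C@H](C)CC(=O)OC(C)(C)C)[C@](C)(CCO[Si](C)(C)C(C)(C)C)/C=C/C
F7 | step 11 | phosphonate aldehyde (C9 formyl) | COP(=O)(OC)CC(=O)C(C)(C)[C@@H](OS(=O)(=O)c1ccc(C)cc1)[C@H]([C@H](C)CC(=O)OC(C)(C)C)[C@](C)(CCO[Si](C)(C)C(C)(C)C)C=O
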